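## Retrosynthetic overview

1. Tatanan B (13) ⇒ phenol–styrene 12: the last step closes the only new ring (C6–C11) by proton-triggered attack of the phenol para-carbon, which also turns ring C into the dienone.
2. 12 ⇒ aryl bromide 11 by aryl C–O bond formation (Pd-catalysed hydroxylation). This is the pivot of the route: the oxygen that becomes the dienone C=O is installed late, and until then Br keeps ring C inert to the cations used earlier.
3. 11 ⇒ benzylic alcohol 9 + α-asarone (C9–C10 bond, sets C9).
4. 9 ⇒ aldehyde 5 + aryl Grignard reagent; 5 ⇒ allylic alcohol 3 + propanal (sets C7 and C8); 3 ⇒ 4-bromo-2,5-dimethoxybenzaldehyde + vinylmagnesium bromide.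
5. Ring order: no ring is built before the end; the cyclohexane ring forms last, in the same event that dearomatises ring C.

Assumption: the six stereocentres in the SMILES (6S,7R,8S,9S,10R,11R by my CIP assignment) define the target completely; no stereo-axis is specified, so none is controlled.

Locants C6–C11 are those of the spiro[5.5]undecane core of 13 (C6 spiro, C7 CHEt, C8 CHMe, C9 CHAr, C10 CHMe, C11 CHAr). Ring A is the aryl on C11, ring B the aryl on C9, ring C the ring that becomes the dienone.

## Route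

Step 1
Reactants: 1 4-bromo-2,5-dimethoxybenzaldehyde; 2 vinylmagnesium bromide
Product: 3 rac-1-(4-bromo-2,5-dimethoxyphenyl)prop-2-en-1-ol
Conditions: CH2=CHMgBr (1.2 equiv), THF, −78 → 0 °C; then H2O
Reagents that add atoms: none
Why: Grignard 1,2-addition to the aldehyde; the carbinol centre is left racemic on purpose because the next step ionises it.

Step 2
Reactants: 3 rac-1-(4-bromo-2,5-dimethoxyphenyl)prop-2-en-1-ol; 4 propanal
Product: 5 (2S,3R)-3-(4-bromo-2,5-dimethoxyphenyl)-2-methylpent-4-enal
Conditions: [Ir(cod)Cl]2 (3 mol %), (S)-5-(dinaphtho[2,1-d:1′,2′-f][1,3,2]dioxaphosphepin-4-yl)-5H-dibenzo[b,f]azepine (12 mol %), (R)-2-{bis[3,5-bis(trifluoromethyl)phenyl][(trimethylsilyl)oxy]methyl}pyrrolidine (10 mol %), (MeO)2P(O)OH (10 mol %), propanal (3 equiv), ClCH2CH2Cl, 25 °C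
Reagents that add atoms: none
Why: Stereodivergent dual catalysis (iridium-catalysed branched-selective allylic substitution merged with enamine catalysis), in which both enantiomers of 3 give the same allyl-iridium species, the phosphoramidite–olefin ligand fixes the aryl-bearing centre (3R, C7 of the target) and the amine independently fixes the α-centre (2S, C8); the (R)-amine follows the usual shielding model, whereas the (S)-ligand is my unconfirmed assignment, to be checked on the first batch and swapped for its antipode if the benzylic centre comes out opposite.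

Step 3
Reactants: 5 (2S,3R)-3-(4-bromo-2,5-dimethoxyphenyl)-2-methylpent-4-enal; 6 1-bromo-2,4,5-trimethoxybenzene
Product: 8 (2S,3R)-3-(4-bromo-2,5-dimethoxyphenyl)-2-methyl-1-(2,4,5-trimethoxyphenyl)pent-4-en-1-ol (both C1 epimers), via aryl Grignard reagent 7 (not isolated)
Conditions: 6, Mg, LiCl, THF, 25 °C; then 5, −78 → −20 °C; then H2O
Reagents that add atoms: none
Why: LiCl-assisted magnesium insertion followed by Grignard 1,2-addition at low temperature, which spares the α-stereocentre and the aryl bromide; the new carbinol centre forms as a mixture and is erased when it is ionised in step 5.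

Step 4
Reactants: 8 (2S,3R)-3-(4-bromo-2,5-dimethoxyphenyl)-2-methyl-1-(2,4,5-trimethoxyphenyl)pent-4-en-1-ol (both C1 epimers)
Product: 9 (2S,3R)-3-(4-bromo-2,5-dimethoxyphenyl)-2-methyl-1-(2,4,5-trimethoxyphenyl)pentan-1-ol (both C1 epimers)
Conditions: H2 (1 atm), RhCl(PPh3)3 (5 mol %), benzene/EtOH 1:1, 25 °C
Reagents that add atoms: none
Why: Homogeneous hydrogenation with RhCl(PPh3)3 reduces only the monosubstituted alkene to the ethyl group and leaves the aryl bromide, the benzylic alcohol and both stereocentres untouched; no new stereocentre is formed.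

Step 5
Reactants: 9 (2S,3R)-3-(4-bromo-2,5-dimethoxyphenyl)-2-methyl-1-(2,4,5-trimethoxyphenyl)pentan-1-ol (both C1 epimers); 10 α-asarone [(E)-1,2,4-trimethoxy-5-(prop-1-en-1-yl)benzene]
Product: 11 (1E,3S,4S,5R)-5-(4-bromo-2,5-dimethoxyphenyl)-2,4-dimethyl-1,3-bis(2,4,5-trimethoxyphenyl)hept-1-ene
Conditions: 10 (3 equiv), Ca(NTf2)2 (5 mol %), n-Bu4NPF6 (5 mol %), CH2Cl2/(CF3)2CHOH 9:1, −40 °C, slow addition of 9
Reagents that add atoms: none
Why: Dehydrative SN1 alkenylation (benzylic cation–olefin coupling with E1 termination), in which the 2,4,5-trimethoxybenzyl cation sits in the allylic-strain-minimised conformer with the C8–H eclipsing ring B, asarone attacks through its β-carbon on the face opposite the CH(Et)Ar group to set C9 (3S), the new benzylic cation loses the C10 proton to give the conjugated E-styrene, the bromine keeps ring C too electron-poor to trap either cation as an indane, and the minor C9 epimer is removed by chromatography.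

Step 6
Reactants: 11 (1E,3S,4S,5R)-5-(4-bromo-2,5-dimethoxyphenyl)-2,4-dimethyl-1,3-bis(2,4,5-trimethoxyphenyl)hept-1-ene
Product: 12 4-[(3R,4S,5S,6E)-4,6-dimethyl-5,7-bis(2,4,5-trimethoxyphenyl)hept-6-en-3-yl]-2,5-dimethoxyphenol
Conditions: Pd2(dba)3 (2 mol %), 2-di-tert-butylphosphino-2′,4′,6′-triisopropylbiphenyl (8 mol %), KOH (3 equiv), 1,4-dioxane/H2O 1:1, 90 °C, argon; then pH 7 phosphate buffer
Reagents that add atoms: potassium hydroxide, [K+].[OH-]
Why: Palladium-catalysed hydroxylation of the aryl bromide (C–O cross-coupling with hydroxide, the bulky biaryl phosphine driving C–O reductive elimination) makes the aryl C–O bond that becomes the dienone carbonyl and converts the so far silent ring C into the most nucleophilic arene of the molecule; no stereocentre is touched.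

Step 7
Reactants: 12 4-[(3R,4S,5S,6E)-4,6-dimethyl-5,7-bis(2,4,5-trimethoxyphenyl)hept-6-en-3-yl]-2,5-dimethoxyphenol
Product: 13 tatanan B
Conditions: (PhO)2P(O)OH (10 mol %), (CF3)2CHOH, 0 → 25 °C, argon
Reagents that add atoms: none
Why: Proposed new method: phosphoric-acid-catalysed protonative dearomative spirocyclisation (a redox-neutral cycloisomerisation), in which the acid reversibly protonates the electron-rich trisubstituted styrene at C10, the resulting 2,4,5-trimethoxybenzyl cation is captured through a chair by the ring-C carbon para to the free OH, and the phosphate removes the phenolic proton to release the dienone and the catalyst; C10 is set because the cation epimer with an axial C10-methyl (1,3-diaxial to the axial C8-methyl) cannot close and reverts to the styrene, C11 by the equatorial position of ring A, and C6 because the ring-C methoxy group ortho to the tether stays next to the C7–H and ends equatorial; the closest known reaction types are acid-catalysed intramolecular hydroarylation of styrenes and ipso-Friedel–Crafts dearomatisation of para-substituted phenols by benzylic or allyl cations.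

## Compound list

1 | 4-bromo-2,5-dimethoxybenzaldehyde | O=Cc1cc(OC)c(Br)cc1OC | starting material
2 | vinylmagnesium bromide | C=C[Mg]Br | starting material
3 | rac-1-(4-bromo-2,5-dimethoxyphenyl)prop-2-en-1-ol | C=CC(O)c1cc(OC)c(Br)cc1OC | intermediate
4 | propanal | CCC=O | starting material
5 | (2S,3R)-3-(4-bromo-2,5-dimethoxyphenyl)-2-methylpent-4-enal | C=C[C@@H](c1cc(OC)c(Br)cc1OC)[C@H](C)C=O | intermediate
6 | 1-bromo-2,4,5-trimethoxybenzene | COc1cc(OC)c(OC)cc1Br | starting material
7 | (2,4,5-trimethoxyphenyl)magnesium bromide (aryl Grignard reagent, not isolated) | COc1cc(OC)c(OC)cc1[Mg]Br | intermediate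
8 | (2S,3R)-3-(4-bromo-2,5-dimethoxyphenyl)-2-methyl-1-(2,4,5-trimethoxyphenyl)pent-4-en-1-ol (both C1 epimers) | C=C[C@@H](c1cc(OC)c(Br)cc1OC)[C@H](C)C(O)c1cc(OC)c(OC)cc1OC | intermediate
9 | (2S,3R)-3-(4-bromo-2,5-dimethoxyphenyl)-2-methyl-1-(2,4,5-trimethoxyphenyl)pentan-1-ol (both C1 epimers) | CC[C@@H](c1cc(OC)c(Br)cc1OC)[C@H](C)C(O)c1cc(OC)c(OC)cc1OC | intermediate
10 | α-asarone, (E)-1,2,4-trimethoxy-5-(prop-1-en-1-yl)benzene | C/C=C/c1cc(OC)c(OC)cc1OC | starting material
11 | (1E,3S,4S,5R)-5-(4-bromo-2,5-dimethoxyphenyl)-2,4-dimethyl-1,3-bis(2,4,5-trimethoxyphenyl)hept-1-ene | CC[C@@H](c1cc(OC)c(Br)cc1OC)[C@H](C)[C@H](c1cc(OC)c(OC)cc1OC)/C(C)=C/c1cc(OC)c(OC)cc1OC | intermediate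
12 | 4-[(3R,4S,5S,6E)-4,6-dimethyl-5,7-bis(2,4,5-trimethoxyphenyl)hept-6-en-3-yl]-2,5-dimethoxyphenol | CC[C@@H](c1cc(OC)c(O)cc1OC)[C@H](C)[C@H](c1cc(OC)c(OC)cc1OC)/C(C)=C/c1cc(OC)c(OC)cc1OC | intermediate
13 | tatanan B, (6S,7R,8S,9S,10R,11R)-7-ethyl-1,4-dimethoxy-8,10-dimethyl-9,11-bis(2,4,5-trimethoxyphenyl)spiro[5.5]undeca-1,4-dien-3-one | CC[C@@H]1[C@H](C)[C@H](c2cc(OC)c(OC)cc2OC)[C@@H](C)[C@H](c2cc(OC)c(OC)cc2OC)[C@]12C=C(OC)C(=O)C=C2OC | target

## Step count and risks

Total step count: 7. Longest linear sequence: 7 (from 1).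

The three steps most likely to fail:

1. The coupling of 9 with α-asarone (step 5). The cation next to C8 can lose the C8 proton, which would erase that centre; asarone can oligomerise; and the second cation can close onto ring B as an indane. The fallback sets out from 9 and comes back at 11, replacing the alkene by a silyl enol ether that traps the cation irreversibly at −78 °C. Commercial 1-(2,4,5-trimethoxyphenyl)propan-1-one is converted with LiN(SiMe3)2 and Me3SiCl in THF at −78 °C into (Z)-trimethyl{[1-(2,4,5-trimethoxyphenyl)prop-1-en-1-yl]oxy}silane F1. Alcohol 9 and F1 with Me3SiOTf (10 mol %) in CH2Cl2 at −78 °C (Mukaiyama-type SN1 alkylation, same facial control at C9) give (3S,4S,5R)-5-(4-bromo-2,5-dimethoxyphenyl)-2,4-dimethyl-1,3-bis(2,4,5-trimethoxyphenyl)heptan-1-one F2 as a mixture at C2. NaBH4 in MeOH at 0 °C gives (3S,4S,5R)-5-(4-bromo-2,5-dimethoxyphenyl)-2,4-dimethyl-1,3-bis(2,4,5-trimethoxyphenyl)heptan-1-ol F3. Ms2O and Et3N in CH2Cl2 at 0 °C eliminate the benzylic mesylate to the conjugated styrene 11; the mixed centre at C2 disappears in this elimination.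

2. The hydroxylation of 11 (step 6). The bromide is electron-rich and flanked by a methoxy group, and the product is an air-sensitive methoxyhydroquinone-type phenol under hot base. The fallback sets out from 11 and comes back at 12, forming the C–O bond by oxidation of a C–B bond instead of by reductive elimination from palladium. Miyaura borylation (Pd(dppf)Cl2, B2pin2, KOAc, 1,4-dioxane, 90 °C) gives 2-{4-[(3R,4S,5S,6E)-4,6-dimethyl-5,7-bis(2,4,5-trimethoxyphenyl)hept-6-en-3-yl]-2,5-dimethoxyphenyl}-4,4,5,5-tetramethyl-1,3,2-dioxaborolane F4. NaBO3·4H2O in THF/H2O at 25 °C then gives 12 under near-neutral conditions.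

3. The cycloisomerisation of 12 (step 7, the proposed new step). The acid may be too weak to protonate the styrene, or acid-mediated reopening of the dienone may drain material into the ring-B indane. The fallback uses only known reaction types, sets out from 12 and comes back at 13, and closes the ring under base instead of acid. Markovnikov addition of HCl (1 M in Et2O, 1.1 equiv, CH2Cl2, −78 °C) gives 4-[(3R,4S,5S)-7-chloro-4,6-dimethyl-5,7-bis(2,4,5-trimethoxyphenyl)heptan-3-yl]-2,5-dimethoxyphenol F5, which is not isolated. KOt-Bu (2.2 equiv) in THF at −78 → 0 °C forms the phenoxide, whose para-carbon displaces the benzylic chloride (Winstein-type Ar1-6 dienone closure) to give 13. The chloride epimer that would need an axial C10-methyl eliminates back to 12 and is recycled.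

## Further compounds

F1 | step 5 | (Z)-trimethyl{[1-(2,4,5-trimethoxyphenyl)prop-1-en-1-yl]oxy}silane | C/C=C(\O[Si](C)(C)C)c1cc(OC)c(OC)cc1OC
F2 | step 5 | (3S,4S,5R)-5-(4-bromo-2,5-dimethoxyphenyl)-2,4-dimethyl-1,3-bis(2,4,5-trimethoxyphenyl)heptan-1-one (both C2 epimers) | CC[C@@H](c1cc(OC)c(Br)cc1OC)[C@H](C)[C@H](c1cc(OC)c(OC)cc1OC)C(C)C(=O)c1cc(OC)c(OC)cc1OC
F3 | step 5 | (3S,4S,5R)-5-(4-bromo-2,5-dimethoxyphenyl)-2,4-dimethyl-1,3-bis(2,4,5-trimethoxyphenyl)heptan-1-ol (C1 and C2 epimers) | CC[C@@H](c1cc(OC)c(Br)cc1OC)[C@H](C)[C@H](c1cc(OC)c(OC)cc1OC)C(C)C(O)c1cc(OC)c(OC)cc1OC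
F4 | step 6 | 2-{4-[(3R,4S,5S,6E)-4,6-dimethyl-5,7-bis(2,4,5-trimethoxyphenyl)hept-6-en-3-yl]-2,5-dimethoxyphenyl}-4,4,5,5-tetramethyl-1,3,2-dioxaborolane | CC[C@@H](c1cc(OC)c(B2OC(C)(C)C(C)(C)O2)cc1OC)[C@H](C)[C@H](c1cc(OC)c(OC)cc1OC)/C(C)=C/c1cc(OC)c(OC)cc1OC
F5 | step 7 | 4-[(3R,4S,5S)-7-chloro-4,6-dimethyl-5,7-bis(2,4,5-trimethoxyphenyl)heptan-3-yl]-2,5-dimethoxyphenol (C6 and C7 epimers) | CC[C@@H](c1cc(OC)c(O)cc1OC)[C@H](C)[C@H](c1cc(OC)c(OC)cc1OC)C(C)C(Cl)c1cc(OC)c(OC)cc1OC
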